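**Retrosynthetic overview**
1. Both oxepanone rings are taken apart last, each at O–C(CH3)2 and at CH2–CH2 (α to the ketone): 22 ⇒ bis(oxetane) diacetate 17 + two 1,1-dimethyl-2-silyloxyallyl cations (from 19), a two-fold formal (4+3) ring expansion.
2. Enabling feature: in each half the ring-fusion oxygen, C-7, the quaternary C-6 and its CH2 (C-5) form a trans-fused oxetane (7-oxabicyclo[4.2.0]octane), i.e. a Lewis-basic oxygen next to a primary C–O bond whose cleavage releases the ring strain.
3. Oxetanes ⇐ 1,3-diols ⇐ hydroxyl-directed C–H silylation/oxidation of the equatorial methyl of each 2,2-dimethylcyclohexanol (sets C-6 and C-6').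
4. Central CH2–CH2 bond ⇐ Giese coupling of iodide 7 with exo-methylene ketone 5, both from cyclohexane 3; the two epimeric C-10 centres then come from MeCeCl2 on the ketone (axial OH) and from epoxidation/hydride on the exocyclic alkene (equatorial OH).
5. Ring order: cyclohexanes first (Shi epoxidation of geranyl acetate sets C-7, titanocene radical cyclisation relays C-11), then the two oxetanes, then both oxepanones in the final step.

Key step: step 15

Remark: locants follow the squalene skeleton (C-2 = CMe2, C-3 = C=O, C-4/C-5 = ring CH2CH2, C-6 = quaternary ring-fusion C, C-7 = ring-fusion CH–O, C-10 = C(CH3)OAc, C-11 = CH, C-12 = central CH2); half A carries the axial acetate (10R), half B (primed locants) the equatorial acetate (10S).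

**Route**

Step 1
Reactants: 1 geranyl acetate
Product: 2 (6S)-6,7-epoxygeranyl acetate
Conditions: 1,2:4,5-di-O-isopropylidene-β-L-erythro-2,3-hexodiulo-2,6-pyranose (enantiomer of the Shi ketone, 0.3 equiv), KHSO5 (Oxone), K2CO3, Bu4NHSO4, MeCN/CH2(OMe)2, aq. Na2B4O7 buffer, 0 °C
Reagents that add atoms: potassium peroxymonosulfate, [K+].[O-]S(=O)(=O)OO
Why: Shi epoxidation; the chiral dioxirane attacks the electron-rich 6,7-alkene (the 2,3-alkene is deactivated by the allylic acetate) through a spiro transition state and sets C-7 as S.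

Step 2
Reactants: 2 (6S)-6,7-epoxygeranyl acetate
Product: 3 [(1R,3S)-3-hydroxy-2,2-dimethyl-6-methylidenecyclohexyl]methyl acetate
Conditions: Cp2TiCl2 (2.2 equiv), Mn powder, THF, 25 °C; then dilute aq. HCl
Reagents that add atoms: none
Why: Nugent–RajanBabu epoxide opening by Cp2TiCl (trivalent titanium) gives the tertiary β-titanoxy radical, which closes 6-endo-trig through a chair with the titanoxy and CH2OAc groups equatorial (sets C-11 from C-7), and the tertiary radical is trapped by a second Cp2TiCl and loses β-hydride to give the exocyclic alkene.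

Step 3
Reactants: 3 [(1R,3S)-3-hydroxy-2,2-dimethyl-6-methylidenecyclohexyl]methyl acetate
Product: 5 (4S)-4-hydroxy-3,3-dimethyl-2-methylidenecyclohexan-1-one, via β-acetoxy ketone 4 (not isolated)
Conditions: O3, CH2Cl2/MeOH, −78 °C; Me2S, −78 → 25 °C; then DBU, CH2Cl2, 0 °C
Reagents that add atoms: ozone, O=[O+][O-]
Why: Ozonolysis (Criegee mechanism) of the only alkene gives the C-10 ketone, and E1cB loss of acetate from the β-acetoxy ketone gives the exo-methylene ketone.

Step 4
Reactants: 3 [(1R,3S)-3-hydroxy-2,2-dimethyl-6-methylidenecyclohexyl]methyl acetate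
Product: 6 (1S,3R)-3-(hydroxymethyl)-2,2-dimethyl-4-methylidenecyclohexan-1-ol
Conditions: K2CO3 (cat.), MeOH, 25 °C
Reagents that add atoms: none
Why: Base-catalysed transesterification of the primary acetate; no stereocenter is touched.

Step 5
Reactants: 6 (1S,3R)-3-(hydroxymethyl)-2,2-dimethyl-4-methylidenecyclohexan-1-ol
Product: 7 (1S,3R)-3-(iodomethyl)-2,2-dimethyl-4-methylidenecyclohexan-1-ol
Conditions: I2, PPh3, imidazole, CH2Cl2, 0 °C
Reagents that add atoms: iodine, II
Why: Appel-type iodination by SN2 at the primary carbinol; the secondary hydroxyl next to the quaternary carbon is too hindered to react.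

Step 6
Reactants: 7 (1S,3R)-3-(iodomethyl)-2,2-dimethyl-4-methylidenecyclohexan-1-ol; 5 (4S)-4-hydroxy-3,3-dimethyl-2-methylidenecyclohexan-1-one (1.5 equiv)
Product: 8 (2S,4S)-4-hydroxy-2-{2-[(1R,3S)-3-hydroxy-2,2-dimethyl-6-methylidenecyclohexyl]ethyl}-3,3-dimethylcyclohexan-1-one
Conditions: (Me3Si)3SiH (slow addition), AIBN (cat.), toluene, 80 °C
Reagents that add atoms: none
Why: Giese reaction; the primary C-12' radical adds to the CH2 terminus of the enone, and the α-keto radical takes hydrogen from the silane on the face opposite the axial C-6 methyl, which places the new chain equatorial at C-11 (also the thermodynamic epimer).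

Step 7
Reactants: 8 (2S,4S)-4-hydroxy-2-{2-[(1R,3S)-3-hydroxy-2,2-dimethyl-6-methylidenecyclohexyl]ethyl}-3,3-dimethylcyclohexan-1-one
Product: 9 (1R,2S,4S)-2-{2-[(1R,3S)-3-hydroxy-2,2-dimethyl-6-methylidenecyclohexyl]ethyl}-1,3,3-trimethylcyclohexane-1,4-diol
Conditions: MeLi (excess), CeCl3, THF, −78 °C; aq. NH4Cl
Reagents that add atoms: methyllithium, [Li]C
Why: Organocerium 1,2-addition to the enolisable ketone; the axial face is blocked by the 1,3-diaxial C-6 methyl, so methyl enters equatorially and C-10 is set with the axial hydroxyl (10R).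

Step 8
Reactants: 9 (1R,2S,4S)-2-{2-[(1R,3S)-3-hydroxy-2,2-dimethyl-6-methylidenecyclohexyl]ethyl}-1,3,3-trimethylcyclohexane-1,4-diol
Product: 10 (1R,2S,4S)-2-{2-[(3S,4S,6S)-6-hydroxy-5,5-dimethyl-1-oxaspiro[2.5]octan-4-yl]ethyl}-1,3,3-trimethylcyclohexane-1,4-diol
Conditions: mCPBA, NaHCO3, CH2Cl2, 0 °C
Reagents that add atoms: 3-chloroperoxybenzoic acid, OOC(=O)c1cccc(Cl)c1
Why: Prilezhaev epoxidation of the exocyclic alkene from the equatorial face (the axial face is shielded by the axial C-6' methyl) sets C-10' with the oxygen equatorial.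

Step 9
Reactants: 10 (1R,2S,4S)-2-{2-[(3S,4S,6S)-6-hydroxy-5,5-dimethyl-1-oxaspiro[2.5]octan-4-yl]ethyl}-1,3,3-trimethylcyclohexane-1,4-diol
Product: 11 (1R,2S,4S)-2-{2-[(1S,3S,6S)-3,6-dihydroxy-2,2,6-trimethylcyclohexyl]ethyl}-1,3,3-trimethylcyclohexane-1,4-diol
Conditions: LiEt3BH (excess), THF, 0 → 25 °C; aq. NH4Cl
Reagents that add atoms: none
Why: SN2 hydride opening of the spiro-epoxide at its CH2 carbon leaves the C-10'–O bond intact, giving the equatorial tertiary alcohol with an axial methyl (10'S).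

Step 10
Reactants: 11 (1R,2S,4S)-2-{2-[(1S,3S,6S)-3,6-dihydroxy-2,2,6-trimethylcyclohexyl]ethyl}-1,3,3-trimethylcyclohexane-1,4-diol
Product: 14 (1R,2S,3R,4S)-2-{2-[(1S,2R,3S,6S)-3,6-dihydroxy-2-(hydroxymethyl)-2,6-dimethylcyclohexyl]ethyl}-3-(hydroxymethyl)-1,3-dimethylcyclohexane-1,4-diol, via bis(diethylsilyl) ether 12 (not isolated), via bis(oxasilolane) 13 (not isolated)
Conditions: (a) Et2SiH2 (2.5 equiv), [Ir(cod)OMe]2 (cat.), THF, 25 °C; (b) [Ir(cod)OMe]2 (cat.), 3,4,7,8-tetramethyl-1,10-phenanthroline, norbornene, THF, 120 °C; (c) H2O2, KHCO3, THF/MeOH, 50 °C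
Reagents that add atoms: hydrogen peroxide, OO
Why: Hydroxyl-directed iridium-catalysed γ-C–H silylation of the (hydrido)silyl ethers followed by Tamao–Fleming oxidation; the trans-fused oxasilolane forms at the equatorial methyl because the axial methyl is shielded by the 1,3-diaxial C-10 substituent (as for the equatorial C-4 methyl of 3β-hydroxy triterpenoids), which sets C-6 and C-6'.

Step 11
Reactants: 14 (the hexaol above)
Product: 15 bis(primary 4-toluenesulfonate) of 14
Conditions: TsCl (2.2 equiv), pyridine, CH2Cl2, 0 °C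
Reagents that add atoms: 4-toluenesulfonyl chloride, Cc1ccc(cc1)S(Cl)(=O)=O
Why: Sulfonylation is selective for the two primary hydroxyls over the hindered secondary and tertiary ones.

Step 12
Reactants: 15 bis(primary 4-toluenesulfonate) of 14
Product: 16 (1R,2S,3R,6S)-2-{2-[(1R,2S,3S,6S)-3-hydroxy-1,3-dimethyl-7-oxabicyclo[4.2.0]octan-2-yl]ethyl}-1,3-dimethyl-7-oxabicyclo[4.2.0]octan-3-ol
Conditions: NaH (excess), THF, 0 → 50 °C
Reagents that add atoms: none
Why: Intramolecular Williamson etherification (4-exo-tet, assisted by the Thorpe–Ingold effect of the quaternary C-6) closes each trans-fused oxetane without touching C-6 or C-7.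

Step 13
Reactants: 16 (the bis(oxetane) diol above)
Product: 17 diacetate of 16 (both tertiary hydroxyls acetylated)
Conditions: Ac2O, DMAP, Et3N, toluene, 60 °C
Reagents that add atoms: acetic anhydride, CC(=O)OC(C)=O
Why: DMAP-catalysed acylation under base leaves the oxetanes intact and installs the target acetates, which also mask the hydroxyls that would otherwise capture the cation of step 15.

Step 14
Reactants: 18 3-bromo-3-methylbutan-2-one
Product: 19 3-bromo-3-methyl-2-(trimethylsilyloxy)but-1-ene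
Conditions: LiN(iPr)2, Me3SiCl (internal quench), THF, −78 °C
Reagents that add atoms: chlorotrimethylsilane, C[Si](C)(C)Cl
Why: Kinetic enolisation can only occur at the methyl group, and O-silylation at −78 °C traps the enolate before bromide is lost.

Step 15
Reactants: 17 diacetate of 16; 19 3-bromo-3-methyl-2-(trimethylsilyloxy)but-1-ene (4 equiv, slow addition)
Product: 22 CNP0325605.1, via mono-oxepanone (half A annulated) 20 (not isolated), via mono-oxepanone (half B annulated) 21 (not isolated)
Conditions: AgOTf (4 equiv), 2,6-di-tert-butyl-4-methylpyridine, CH2Cl2, −78 → −30 °C, high dilution; aq. NaHCO3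
Reagents that add atoms: none
Why: Proposed new method: AgOTf abstracts bromide from 19 to give the 1,1-dimethyl-2-(trimethylsilyloxy)allyl cation, which is captured at its tertiary terminus by the most basic site of 17, the strained oxetane oxygen, and the enol-ether CH2 of the resulting O-alkyl oxetanium ion then attacks the primary oxetane carbon with C–O cleavage and loss of Me3Si+ to triflate, so the three-carbon unit is inserted into the O–CH2 bond and the ketone appears directly; the same event at the second oxetane (through 20 or 21) gives 22. The closest known reactions are the (4+3) cycloadditions of this same 2-silyloxyallyl cation (from 19 with a silver salt or ZnCl2) with furans and dienes, the capture of oxyallyl cations by alcohol and carbonyl oxygen, and the ring expansions of oxetanes through O-alkyl oxetanium (oxonium ylide) intermediates to tetrahydrofurans and, with carbene-derived enolates, to 1,4-dioxepines. Each oxepanone ring is closed by ring expansion, a 1,4-shift of the CH2 group from oxygen to the enol carbon through a five-membered transition state (formally 5-endo-tet, which is the weak point) that is driven by release of the strain of the trans-fused oxetanium; should triflate open the oxetanium first, the primary triflate can still be closed by the same enol ether in a 7-exo-tet alkylation. No stereocenter is formed: the C-7–O bond is never broken, so C-7 and the quaternary C-6 keep their configurations. The step needs capture by the oxetane oxygen and not by the hindered tertiary acetates, attack at the tertiary and not the CH2 terminus of the cation (the more substituted terminus carries the charge), cleavage of the primary C-5–O and not the secondary neopentylic C-7–O bond (steric control of an SN2-like opening), C- and not O-alkylation (the enol oxygen is silylated), and ring expansion in preference to cationic oligomerisation of the oxetane (slow addition, high dilution, hindered base).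

**Compound list**

1 | geranyl acetate | CC(=O)OC/C=C(\C)CCC=C(C)C | starting material
2 | (6S)-6,7-epoxygeranyl acetate | CC(=O)OC/C=C(\C)CC[C@@H]1OC1(C)C | intermediate
3 | [(1R,3S)-3-hydroxy-2,2-dimethyl-6-methylidenecyclohexyl]methyl acetate | CC(=O)OC[C@H]1C(C)(C)[C@@H](O)CCC1=C | intermediate
4 | [(1R,3S)-3-hydroxy-2,2-dimethyl-6-oxocyclohexyl]methyl acetate (not isolated) | CC(=O)OC[C@H]1C(C)(C)[C@@H](O)CCC1=O | intermediate
5 | (4S)-4-hydroxy-3,3-dimethyl-2-methylidenecyclohexan-1-one | C=C1C(=O)CC[C@H](O)C1(C)C | intermediate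
6 | (1S,3R)-3-(hydroxymethyl)-2,2-dimethyl-4-methylidenecyclohexan-1-ol | OC[C@H]1C(C)(C)[C@@H](O)CCC1=C | intermediate
7 | (1S,3R)-3-(iodomethyl)-2,2-dimethyl-4-methylidenecyclohexan-1-ol | IC[C@H]1C(C)(C)[C@@H](O)CCC1=C | intermediate
8 | (2S,4S)-4-hydroxy-2-{2-[(1R,3S)-3-hydroxy-2,2-dimethyl-6-methylidenecyclohexyl]ethyl}-3,3-dimethylcyclohexan-1-one | C(C[C@H]1C(C)(C)[C@@H](O)CCC1=O)[C@H]1C(C)(C)[C@@H](O)CCC1=C | intermediate
9 | (1R,2S,4S)-2-{2-[(1R,3S)-3-hydroxy-2,2-dimethyl-6-methylidenecyclohexyl]ethyl}-1,3,3-trimethylcyclohexane-1,4-diol | C(C[C@H]1C(C)(C)[C@@H](O)CC[C@@]1(C)O)[C@H]1C(C)(C)[C@@H](O)CCC1=C | intermediate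
10 | (1R,2S,4S)-2-{2-[(3S,4S,6S)-6-hydroxy-5,5-dimethyl-1-oxaspiro[2.5]octan-4-yl]ethyl}-1,3,3-trimethylcyclohexane-1,4-diol | C(C[C@H]1C(C)(C)[C@@H](O)CC[C@@]1(C)O)[C@H]1C(C)(C)[C@@H](O)CC[C@@]12CO2 | intermediate
11 | (1R,2S,4S)-2-{2-[(1S,3S,6S)-3,6-dihydroxy-2,2,6-trimethylcyclohexyl]ethyl}-1,3,3-trimethylcyclohexane-1,4-diol | C(C[C@H]1C(C)(C)[C@@H](O)CC[C@@]1(C)O)[C@H]1C(C)(C)[C@@H](O)CC[C@]1(C)O | intermediate
12 | bis(diethylsilyl) ether of 11 at both secondary hydroxyls (not isolated) | C(C[C@H]1C(C)(C)[C@@H](O[SiH](CC)CC)CC[C@@]1(C)O)[C@H]1C(C)(C)[C@@H](O[SiH](CC)CC)CC[C@]1(C)O | intermediate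
13 | bis(oxasilolane): each C-7 oxygen and equatorial C-6 CH2 bridged by SiEt2 (not isolated) | C(C[C@H]1[C@]2(C)C[Si](CC)(CC)O[C@H]2CC[C@@]1(C)O)[C@H]1[C@]2(C)C[Si](CC)(CC)O[C@H]2CC[C@]1(C)O | intermediate
14 | (1R,2S,3R,4S)-2-{2-[(1S,2R,3S,6S)-3,6-dihydroxy-2-(hydroxymethyl)-2,6-dimethylcyclohexyl]ethyl}-3-(hydroxymethyl)-1,3-dimethylcyclohexane-1,4-diol | C(C[C@H]1[C@](C)(CO)[C@@H](O)CC[C@@]1(C)O)[C@H]1[C@](C)(CO)[C@@H](O)CC[C@]1(C)O | intermediate
15 | bis(primary 4-toluenesulfonate) of 14 | C(C[C@H]1[C@](C)(COS(=O)(=O)c2ccc(C)cc2)[C@@H](O)CC[C@@]1(C)O)[C@H]1[C@](C)(COS(=O)(=O)c2ccc(C)cc2)[C@@H](O)CC[C@]1(C)O | intermediate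
16 | (1R,2S,3R,6S)-2-{2-[(1R,2S,3S,6S)-3-hydroxy-1,3-dimethyl-7-oxabicyclo[4.2.0]octan-2-yl]ethyl}-1,3-dimethyl-7-oxabicyclo[4.2.0]octan-3-ol | C(C[C@H]1[C@]2(C)CO[C@H]2CC[C@@]1(C)O)[C@H]1[C@]2(C)CO[C@H]2CC[C@]1(C)O | intermediate
17 | diacetate of 16 | C(C[C@H]1[C@]2(C)CO[C@H]2CC[C@@]1(C)OC(C)=O)[C@H]1[C@]2(C)CO[C@H]2CC[C@]1(C)OC(C)=O | intermediate
18 | 3-bromo-3-methylbutan-2-one | CC(=O)C(C)(C)Br | starting material
19 | 3-bromo-3-methyl-2-(trimethylsilyloxy)but-1-ene | C=C(O[Si](C)(C)C)C(C)(C)Br | intermediate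
20 | mono-oxepanone, half A annulated, half B still oxetane (not isolated) | C(C[C@H]1[C@]2(C)CCC(=O)C(C)(C)O[C@H]2CC[C@@]1(C)OC(C)=O)[C@H]1[C@]2(C)CO[C@H]2CC[C@]1(C)OC(C)=O | intermediate
21 | mono-oxepanone, half B annulated, half A still oxetane (not isolated) | C(C[C@H]1[C@]2(C)CO[C@H]2CC[C@@]1(C)OC(C)=O)[C@H]1[C@]2(C)CCC(=O)C(C)(C)O[C@H]2CC[C@]1(C)OC(C)=O | intermediate
22 | CNP0325605.1: (5aS,6S,7R,9aS)-6-{2-[(5aS,6S,7S,9aS)-7-acetoxy-2,2,5a,7-tetramethyl-3-oxoperhydro-1-benzoxepin-6-yl]ethyl}-2,2,5a,7-tetramethyl-3-oxoperhydro-1-benzoxepin-7-yl acetate | CC(=O)O[C@]1(C)CC[C@@H]2OC(C)(C)C(=O)CC[C@@]2(C)[C@@H]1CC[C@H]1[C@]2(C)CCC(=O)C(C)(C)O[C@H]2CC[C@]1(C)OC(C)=O | target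

**Step count and risks**

Total step count: 15. Longest linear sequence: 13 steps (steps 1, 2, 4–13 and 15).

Steps most likely to fail:

1. Step 15. Cationic oligomerisation of the oxetanes, interception of the oxetanium ions by triflate, or ionisation of the tertiary acetates may override the ring expansion. Fallback (known reactions, from 16 back to 22): BF3·OEt2-promoted opening of both oxetanes at the primary carbon by the kinetic lithium enolate of 3-methylbutan-2-one (LiN(iPr)2, THF, −78 °C) should give the bis(δ-hydroxy ketone) F1. Bromination at the more substituted α-carbon (PhNMe3Br3, THF, 0 °C) should give the bis(tertiary α-bromo ketone) F2. Et3N in (CF3)2CHOH then generates the oxyallyl cations, which the C-7 hydroxyls capture at the tertiary terminus to give the bis(oxepanone) diol F3. Acetylation of the two tertiary hydroxyls (Ac2O, DMAP, Et3N) returns to the route at 22.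

2. Step 10. The two C-6 methyl groups may not be discriminated, or the two-fold C–H silylation may stall after one ring. Fallback (from 11 back to 14): Dess–Martin oxidation of the two secondary hydroxyls gives the diketone F4. MeONH2·HCl/pyridine gives the bis(O-methyl oxime) F5. Oxime-directed C–H acetoxylation (Pd(OAc)2 cat., PhI(OAc)2, AcOH/Ac2O, 80 °C) functionalises the equatorial methyl on each ring through a five-membered palladacycle to give the bis(acetoxymethyl) oxime ether F6. TiCl3/NH4OAc unmasks the ketones to the diketone bis(acetate) F7. NaBH4 attacks axially to give the equatorial diol bis(acetate) F8, and K2CO3/MeOH removes the primary acetates to return at 14.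

3. Step 12. Grob fragmentation of the C-7 alkoxide (cleavage of C-6–C-7 with loss of tosylate) may outrun the strained 4-exo-tet closure. Fallback (from 14 back to 16, bypassing 15): the anionic closure is replaced by a neutral redox condensation that never forms an alkoxide. Mitsunobu cyclodehydration of the 1,3-diols of 14 (PPh3, diisopropyl azodicarboxylate, Zn(S2CNMe2)2, toluene) activates the primary hydroxyls as oxyphosphonium ions and lets the neutral C-7 hydroxyls close the oxetanes; no new compound is made.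

**Further compounds**

F1 | step 15 | bis(δ-hydroxy ketone) from double oxetane opening | C(C[C@H]1[C@](C)(CCC(=O)C(C)C)[C@@H](O)CC[C@@]1(C)O)[C@H]1[C@](C)(CCC(=O)C(C)C)[C@@H](O)CC[C@]1(C)O
F2 | step 15 | bis(tertiary α-bromo ketone) | C(C[C@H]1[C@](C)(CCC(=O)C(C)(C)Br)[C@@H](O)CC[C@@]1(C)O)[C@H]1[C@](C)(CCC(=O)C(C)(C)Br)[C@@H](O)CC[C@]1(C)O
F3 | step 15 | bis(oxepanone) diol (22 without the two acetyl groups) | C(C[C@H]1[C@]2(C)CCC(=O)C(C)(C)O[C@H]2CC[C@@]1(C)O)[C@H]1[C@]2(C)CCC(=O)C(C)(C)O[C@H]2CC[C@]1(C)O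
F4 | step 10 | diketone (both C-7 carbinols of 11 oxidised) | C(C[C@H]1C(C)(C)C(=O)CC[C@@]1(C)O)[C@H]1C(C)(C)C(=O)CC[C@]1(C)O
F5 | step 10 | bis(O-methyl oxime) of F4 | C(C[C@H]1C(C)(C)/C(=N/OC)CC[C@@]1(C)O)[C@H]1C(C)(C)/C(=N/OC)CC[C@]1(C)O
F6 | step 10 | bis(acetoxymethyl) bis(O-methyl oxime) | C(C[C@H]1[C@](C)(COC(C)=O)/C(=N/OC)CC[C@@]1(C)O)[C@H]1[C@](C)(COC(C)=O)/C(=N/OC)CC[C@]1(C)O
F7 | step 10 | diketone bis(acetate) | C(C[C@H]1[C@](C)(COC(C)=O)C(=O)CC[C@@]1(C)O)[C@H]1[C@](C)(COC(C)=O)C(=O)CC[C@]1(C)O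
F8 | step 10 | equatorial diol bis(acetate) (14 with both primary hydroxyls acetylated) | C(C[C@H]1[C@](C)(COC(C)=O)[C@@H](O)CC[C@@]1(C)O)[C@H]1[C@](C)(COC(C)=O)[C@@H](O)CC[C@]1(C)O
F0 | step 12 | none | none
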